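**Assumption:** briarane numbering is used throughout (C1–C10 ten-membered ring, C1/C10–C14 six-membered ring, Me-15 on C1, C16 exo-methylene on C5, C17–C19 lactone, Me-20 on C11). "β" is the face carrying Me-15. The target is 1S,2S,6S,7R,8R,9S,10S,11R,12S,13S,14R,17R.

## Retrosynthetic overview

1. The ten-membered ring is closed last by ethylene-assisted ring-closing enyne metathesis of a C2 vinyl carbinol acetate with a C4≡C5 alkyne; this makes the 3Z-alkene and the C5=C16 exo-methylene next to an already installed C6–Cl.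
2. The γ-lactone (C7–O, C8–OH, C17) comes from an intramolecular Reformatsky reaction onto a C8 ketone; the 13,14-epoxide from a 12α-OH-directed epoxidation.
3. The cyclohexene (C1, C10–C14) comes from a Diels–Alder reaction of a (Z)-2-silyloxypentadiene with an (E)-α-methyl enal; the C9 stereocentre directs the face and sets C1 and C10.
4. The enal carries C5–C10 from D-galactose (bought as IPTG): galactose C1–C6 become C10, C9, C8, C7, C6, C5. C6–Cl is made by SN2 inversion of galactose O5.
5. Ring order: cyclohexene, then γ-lactone, then epoxide, then ten-membered ring.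

## Route

**Step 1**
Reactants: 1, isopropyl 1-thio-β-D-galactopyranoside (IPTG)
Product: 2, isopropyl 3,4-O-isopropylidene-1-thio-β-D-galactopyranoside
Conditions: 2,2-dimethoxypropane, CSA (cat.), acetone, rt; then aq. AcOH work-up
Reagents that add atoms: 2,2-dimethoxypropane, COC(C)(C)OC
Why: Thermodynamic acetalization takes the cis-3,4-diol selectively, leaving O2 and O6 free.

**Step 2**
Reactants: 2
Product: 3, the 6-aldehyde of 2 (galacto-hexodialdo-1,5-pyranoside)
Conditions: TEMPO (cat.), PhI(OAc)2, CH2Cl2, rt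
Reagents that add atoms: none
Why: Oxoammonium (TEMPO/BAIB) oxidation is selective for the primary alcohol and tolerates the thioglycoside and the secondary 2-OH.

**Step 3**
Reactants: 3
Product: 4, isopropyl 6,7-dideoxy-3,4-O-isopropylidene-1-thio-β-D-galacto-hept-6-ynopyranoside
Conditions: Bestmann–Ohira reagent, K2CO3, MeOH, 0 °C to rt
Reagents that add atoms: dimethyl (1-diazo-2-oxopropyl)phosphonate, COP(=O)(OC)C(=[N+]=[N-])C(C)=O
Why: Ohira–Bestmann (Seyferth–Gilbert) homologation gives the terminal alkyne (future C4≡C5) without epimerizing C5, as in the diacetone-galactose series.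

**Step 4**
Reactants: 4
Product: 5, the 2-O-TBS ether of 4
Conditions: TBSOTf, 2,6-lutidine, CH2Cl2, 0 °C
Reagents that add atoms: TBSOTf, CC(C)(C)[Si](C)(C)OS(=O)(=O)C(F)(F)F
Why: Silylation of the only free hydroxyl protects the future C9–OH with a non-migrating group.

**Step 5**
Reactants: 5
Product: 6, 2-O-TBS-6,7-dideoxy-3,4-O-isopropylidene-D-galacto-hept-6-ynopyranose (lactol, anomeric mixture)
Conditions: NBS, NaHCO3, acetone/H2O 9:1, 0 °C
Reagents that add atoms: water, O
Why: Halonium activation of the thioglycoside and hydrolysis frees the anomeric carbon under conditions that spare the acetonide, TBS ether and alkyne.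

**Step 6**
Reactants: 6
Product: 7, (E)-α-methyl enal with C9–OTBS, C8/C7 cis-acetonide and a free (6R) propargylic OH
Conditions: Ph3P=C(CH3)CHO, toluene, 100 °C
Reagents that add atoms: 2-(triphenylphosphoranylidene)propanal, CC(C=O)=P(c1ccccc1)(c1ccccc1)c1ccccc1
Why: Wittig olefination of the open-chain aldehyde with a stabilized ylide gives the E-trisubstituted enal (C2, C1, Me-15) and releases galactose O5 as the only free hydroxyl.

**Step 7**
Reactants: 7
Product: 8, the (6S) propargylic chloride (dienophile)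
Conditions: MsCl, Et3N, CH2Cl2, −20 °C; then LiCl, DMF, rt
Reagents that add atoms: lithium chloride, [Li+].[Cl-]
Why: SN2 displacement of the propargylic mesylate by chloride inverts the galactose C5 centre to the C6–Cl configuration of the target.

**Step 8**
Reactants: 9, ethyl vinyl ketone
Product: 10, (Z)-3-(tert-butyldimethylsilyloxy)penta-1,3-diene
Conditions: TBSOTf, Et3N, Et2O, 0 °C
Reagents that add atoms: TBSOTf, CC(C)(C)[Si](C)(C)OS(=O)(=O)C(F)(F)F
Why: Soft enolization of the ethyl ketone gives the Z silyl dienol ether (C14=C13–C12(OTBS)=C11–Me-20).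

**Step 9 (key step)**
Reactants: 8 and 10
Product: 11, Diels–Alder adduct: cyclohexene with C1 (Me, CHO), C12 TBS enol ether, Me-20 on C11 (11-epi, Me-20 α), and the C10 side chain
Conditions: Me2AlCl (1.2 equiv), CH2Cl2, −78 to −40 °C
Reagents that add atoms: none
Why: Lewis-acid Diels–Alder reaction with "para" regiochemistry; A(1,3) strain with Me-15 holds C9–H in the alkene plane and the diene adds anti to the C9–O bond, setting C1 and C10, while the endo (CHO) transition state gives C11 epimeric (corrected in step 12).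

**Step 10**
Reactants: 11
Product: 12, the (2S) vinyl carbinol acetate
Conditions: CH2=CHMgBr/CeCl3, THF, −78 °C; then Ac2O, DMAP, −78 to 0 °C
Reagents that add atoms: vinylmagnesium bromide, C=C[Mg]Br; acetic anhydride, CC(=O)OC(C)=O
Why: Felkin–Anh 1,2-addition of the weakly basic organocerium, anti to the C10 branch, gives the 2S alkoxide, which is trapped as the final C2 acetate.

**Step 11**
Reactants: 12
Product: 13, the C12 enone (C13=C14), still 11-epi
Conditions: Pd(OAc)2, MeCN, rt
Reagents that add atoms: none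
Why: Saegusa–Ito oxidation of the regiodefined silyl enol ether places the double bond at C13=C14.

**Step 12**
Reactants: 13
Product: 14, the enone with Me-20 β (C11 as in the target)
Conditions: TMSOTf, Et3N, CH2Cl2, 0 °C; then TBAF/AcOH, THF, −78 °C
Reagents that add atoms: none
Why: The cross-conjugated silyl dienol ether is protonated kinetically at C11 anti to the pseudo-axial C10 side chain (A(1,2) strain), giving the cis C9/Me-20 relationship; the step is stereoconvergent.

**Step 13**
Reactants: 14
Product: 15, the C7,C8-diol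
Conditions: AcOH/H2O 4:1, 45 °C
Reagents that add atoms: none
Why: Acid hydrolysis removes the acetonide while the hindered secondary TBS ether, the acetate and the chloride survive.

**Step 14**
Reactants: 15
Product: 16, the C7 2-bromopropionate (C8–OH free; mixture at CHBr)
Conditions: 2-bromopropionyl bromide (1.05 equiv), 2,6-lutidine, CH2Cl2, −78 °C
Reagents that add atoms: 2-bromopropionyl bromide, CC(Br)C(=O)Br
Why: Sterically controlled monoacylation; C8–OH is shielded by the C9 OTBS group and the ring, so the C7–OH reacts.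

**Step 15**
Reactants: 16
Product: 17, the C8 ketone
Conditions: Dess–Martin periodinane, NaHCO3, CH2Cl2, 0 °C to rt
Reagents that add atoms: none
Why: Neutral oxidation of the remaining hindered secondary alcohol without eliminating the β-chloride.

**Step 16**
Reactants: 17
Product: 18, the γ-lactone with (8S) tertiary OH and (17R) methyl
Conditions: SmI2 (2.2 equiv), THF, −78 °C
Reagents that add atoms: none
Why: Intramolecular samarium Reformatsky reaction; the enolate tethered on C7–O closes the five-membered ring with C6 trans to C9 (OH cis to C6) and Me-18 cis to OH, which is also the thermodynamic C17 epimer.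

**Step 17**
Reactants: 18
Product: 19, the 12β allylic alcohol
Conditions: NaBH4, CeCl3·7H2O, MeOH, −78 °C
Reagents that add atoms: none
Why: Luche 1,2-reduction; hydride attacks the α-face, anti to the pseudo-axial C10 side chain, giving the 12β-OH.

**Step 18**
Reactants: 19
Product: 20, the 12α formate
Conditions: PPh3, DIAD, HCO2H, THF, 0 °C
Reagents that add atoms: formic acid, O=CO
Why: Mitsunobu inversion of the allylic alcohol; the tertiary C8–OH does not react.

**Step 19**
Reactants: 20
Product: 21, the triol (C9–OH, 12α-OH, C8–OH)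
Conditions: HF·pyridine, THF, 0 °C to rt; then NaHCO3, MeOH/H2O, 0 °C
Reagents that add atoms: none
Why: Fluoride removes the C9 TBS ether and mild methanolysis cleaves the formate while the acetate and lactone remain.

**Step 20**
Reactants: 21
Product: 22, the 13α,14α-epoxide
Conditions: VO(acac)2 (5 mol %), t-BuOOH, CH2Cl2, 0 °C to rt
Reagents that add atoms: tert-butyl hydroperoxide, CC(C)(C)OO
Why: Hydroxyl-directed (vanadium) epoxidation delivers oxygen syn to the 12α-OH and leaves the vinyl group and alkyne untouched.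

**Step 21**
Reactants: 22
Product: 23, the 2,9,12-triacetate
Conditions: Ac2O, pyridine, DMAP (cat.), CH2Cl2, rt
Reagents that add atoms: acetic anhydride, CC(=O)OC(C)=O
Why: Acylation of the two secondary alcohols; the hindered tertiary C8–OH stays free.

**Step 22**
Reactants: 23
Product: 24, brianthein Z
Conditions: Grubbs II (20 mol %), ethylene (1 atm), toluene (1 mM), 80 °C
Reagents that add atoms: ethylene, C=C (supplies the C16 methylene in the cross-metathesis/RCM pathway; the vinyl CH2 leaves as ethylene)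
Why: Ethylene-assisted ring-closing enyne metathesis converts the alkyne to the 2-substituted diene and closes C3=C4; the ten-membered ring enforces the Z-alkene, and the chloride, epoxide and esters are tolerated.

## Compound list

1 | isopropyl 1-thio-β-D-galactopyranoside (IPTG) | CC(C)S[C@H]1[C@H](O)[C@@H](O)[C@@H](O)[C@@H](CO)O1 | starting material
2 | 3,4-O-isopropylidene derivative of 1 | CC(C)S[C@H]1[C@H](O)[C@H]2OC(C)(C)O[C@H]2[C@@H](CO)O1 | intermediate
3 | 6-aldehyde of 2 | CC(C)S[C@H]1[C@H](O)[C@H]2OC(C)(C)O[C@H]2[C@@H](C=O)O1 | intermediate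
4 | 6,7-dideoxy-hept-6-ynopyranoside | CC(C)S[C@H]1[C@H](O)[C@H]2OC(C)(C)O[C@H]2[C@@H](C#C)O1 | intermediate
5 | 2-O-TBS ether of 4 | CC(C)S[C@H]1[C@H](O[Si](C)(C)C(C)(C)C)[C@H]2OC(C)(C)O[C@H]2[C@@H](C#C)O1 | intermediate
6 | lactol (anomeric mixture) | OC1[C@H](O[Si](C)(C)C(C)(C)C)[C@H]2OC(C)(C)O[C@H]2[C@@H](C#C)O1 | intermediate
7 | (E)-enal, (6R) propargylic alcohol | O=C/C(C)=C/[C@H](O[Si](C)(C)C(C)(C)C)[C@H]1OC(C)(C)O[C@H]1[C@H](O)C#C | intermediate
8 | (E)-enal, (6S) propargylic chloride (dienophile) | O=C/C(C)=C/[C@H](O[Si](C)(C)C(C)(C)C)[C@H]1OC(C)(C)O[C@H]1[C@@H](Cl)C#C | intermediate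
9 | ethyl vinyl ketone | C=CC(=O)CC | starting material
10 | (Z)-3-(TBS-oxy)penta-1,3-diene | C=C/C(O[Si](C)(C)C(C)(C)C)=C/C | intermediate
11 | Diels–Alder adduct (C2 aldehyde, C12 TBS enol ether, 11-epi) | O=C[C@]1(C)[C@H]([C@H](C)C(O[Si](C)(C)C(C)(C)C)=CC1)[C@H](O[Si](C)(C)C(C)(C)C)[C@H]2OC(C)(C)O[C@H]2[C@@H](Cl)C#C | intermediate
12 | (2S) vinyl carbinol acetate | C=C[C@H](OC(C)=O)[C@]1(C)[C@H]([C@H](C)C(O[Si](C)(C)C(C)(C)C)=CC1)[C@H](O[Si](C)(C)C(C)(C)C)[C@H]2OC(C)(C)O[C@H]2[C@@H](Cl)C#C | intermediate
13 | C12 enone, 11-epi | C=C[C@H](OC(C)=O)[C@]1(C)[C@H]([C@H](C)C(=O)C=C1)[C@H](O[Si](C)(C)C(C)(C)C)[C@H]2OC(C)(C)O[C@H]2[C@@H](Cl)C#C | intermediate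
14 | C12 enone, Me-20 β | C=C[C@H](OC(C)=O)[C@]1(C)[C@H]([C@@H](C)C(=O)C=C1)[C@H](O[Si](C)(C)C(C)(C)C)[C@H]2OC(C)(C)O[C@H]2[C@@H](Cl)C#C | intermediate
15 | C7,C8-diol | C=C[C@H](OC(C)=O)[C@]1(C)[C@H]([C@@H](C)C(=O)C=C1)[C@H](O[Si](C)(C)C(C)(C)C)[C@@H](O)[C@@H](O)[C@@H](Cl)C#C | intermediate
16 | C7 2-bromopropionate | C=C[C@H](OC(C)=O)[C@]1(C)[C@H]([C@@H](C)C(=O)C=C1)[C@H](O[Si](C)(C)C(C)(C)C)[C@@H](O)[C@@H](OC(=O)C(C)Br)[C@@H](Cl)C#C | intermediate
17 | C8 ketone | C=C[C@H](OC(C)=O)[C@]1(C)[C@H]([C@@H](C)C(=O)C=C1)[C@H](O[Si](C)(C)C(C)(C)C)C(=O)[C@@H](OC(=O)C(C)Br)[C@@H](Cl)C#C | intermediate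
18 | γ-lactone enone | C=C[C@H](OC(C)=O)[C@]1(C)[C@H]([C@@H](C)C(=O)C=C1)[C@H](O[Si](C)(C)C(C)(C)C)[C@]2(O)[C@@H](C)C(=O)O[C@H]2[C@@H](Cl)C#C | intermediate
19 | 12β allylic alcohol | C=C[C@H](OC(C)=O)[C@]1(C)[C@H]([C@@H](C)[C@@H](O)C=C1)[C@H](O[Si](C)(C)C(C)(C)C)[C@]2(O)[C@@H](C)C(=O)O[C@H]2[C@@H](Cl)C#C | intermediate
20 | 12α formate | C=C[C@H](OC(C)=O)[C@]1(C)[C@H]([C@@H](C)[C@H](OC=O)C=C1)[C@H](O[Si](C)(C)C(C)(C)C)[C@]2(O)[C@@H](C)C(=O)O[C@H]2[C@@H](Cl)C#C | intermediate
21 | triol (C9–OH, 12α-OH, C8–OH) | C=C[C@H](OC(C)=O)[C@]1(C)[C@H]([C@@H](C)[C@H](O)C=C1)[C@H](O)[C@]2(O)[C@@H](C)C(=O)O[C@H]2[C@@H](Cl)C#C | intermediate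
22 | 13α,14α-epoxide | C=C[C@H](OC(C)=O)[C@]2(C)[C@H]([C@@H](C)[C@H](O)[C@@H]3O[C@@H]32)[C@H](O)[C@]2(O)[C@@H](C)C(=O)O[C@H]2[C@@H](Cl)C#C | intermediate
23 | 2,9,12-triacetate (enyne) | C=C[C@H](OC(C)=O)[C@]2(C)[C@H]([C@@H](C)[C@H](OC(C)=O)[C@@H]3O[C@@H]32)[C@H](OC(C)=O)[C@]2(O)[C@@H](C)C(=O)O[C@H]2[C@@H](Cl)C#C | intermediate
24 | brianthein Z | C=C1/C=C\[C@H](OC(C)=O)[C@]2(C)[C@H]([C@@H](C)[C@H](OC(C)=O)[C@@H]3O[C@@H]32)[C@H](OC(C)=O)[C@]2(O)[C@@H](C)C(=O)O[C@H]2[C@H]1Cl | target

## Summary

Total steps: 22. Longest linear sequence: 21 (steps 1–7 and 9–22); step 8 is a one-step side branch.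

Steps most likely to fail:

1. **Step 22 (ten-membered ring by enyne metathesis).** The vinyl group is neopentylic and medium-ring closure may stop at the acyclic triene or give E/Z mixtures. Fallback: close the ring at C2–C3 by intramolecular Nozaki–Hiyama–Kishi coupling. This keeps C2 as the aldehyde and converts the alkyne into a (Z)-dienyl iodide (Markovnikov hydroiodination, Stille coupling with (Z)-1,2-bis(tributylstannyl)ethene, iododestannylation). C6 is carried as a silyl ether and the chloride is introduced after ring closure.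

2. **Step 9 (Diels–Alder).** The trisubstituted enal is a sluggish dienophile, and the facial sense (anti to C9–O) is the least certain stereochemical prediction in the route. Fallback: build the cyclohexene by an Ireland–Claisen rearrangement of a lactate-derived allylic ester (chair transition state sets C1/C10), followed by ring-closing metathesis to the C13=C14 alkene.

3. **Step 14 (monoacylation of C7–OH over C8–OH).** It relies only on steric discrimination between two secondary alcohols, and acyl migration is possible. Fallback: differentiate the two oxygens at the sugar stage, with galactose O3 as a PMB ether (Bu2SnO/PMBCl on IPTG) and O4 as a separate silyl ether, so that each is unmasked individually for oxidation and acylation.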